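## Structural features

- The target is the 6-O-vanillate (4-hydroxy-3-methoxybenzoate) of a daucane triol: a cyclopentane (ring A, C1–C5) trans-fused across the C1–C5 bond to a cycloheptene (ring B, C1 and C5–C10).
- Numbering used throughout: C1 is the quaternary ring-fusion carbon with the angular methyl, C2 and C3 are methylenes, C4 is the tertiary carbinol carbon carrying the isopropyl group, C5 is the ring-fusion CH, C6 carries the acyloxy group, C7=C8 is the trisubstituted alkene with the methyl on C8, C9 is the secondary carbinol and C10 a methylene; β is the face of the C1 methyl, and bicyclic intermediates are named as bicyclo[5.3.0]decanes with this numbering.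
- The configurations are 1R (CH3 β), 4R (OH β, isopropyl α), 5S (H α), 6S (O α) and 9S (OH α); C4, C5, C1 and C6 are contiguous, and C9 is related to C6 only through the cis-1,4 arrangement of the two allylic oxygens across C7=C8.
- Fragile groups are the secondary allylic aryl ester at C6 (ionisation, acyl shift to O9 or O4), the allylic alcohol at C9, the free phenol, and the tertiary carbinol at C4, which is 1,3 to O6, so that any C6 ketone would turn C4–C5 into a retro-aldol bond and O4 into a β-leaving group.
- The real difficulty is the all-carbon quaternary C1 at a trans 5–7 ring fusion, flanked by C5 and the fully substituted C4, combined with two oxygens at defined positions and faces of a seven-membered ring.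
- The key step exploits the seven-carbon sequence of ring B, C1–C5–C6–C7–C8–C9(O)–C10: with C5=C6 and C8=C9(O) as double bonds it is a cyclohepta-1,4-diene, the product of the Cope rearrangement of a cis-divinylcyclopropane (C6, C7, C8), whose two halves are a 1-vinylcyclopentene (C7=C6–C5=C1, ring A) and an oxygenated vinylcarbene (C8, C9, C10).
- Ring A with the C1 methyl, the C4 isopropyl group and the C4–O bond maps onto the p-menthane terpinen-4-ol after one ring carbon is pushed out of the ring (it becomes C6), so the tertiary carbinol stereocentre is taken from the chiral pool.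

## Logic of the disconnections

**25 ⇒ 24 ⇒ 23.** The two O–Si bonds (phenol and O4) are cut first, then the C9–H bond. C9 is the one stereocentre not locked to a neighbour, and taking it back to a carbonyl gives a 2-methylcycloheptenone. This removes one stereocentre and both protecting-group problems of the end game. The forward reduction must deliver hydride to the β face of C9 under reagent control without touching the aryl ester, and the final desilylation must be non-basic so that the acyl group stays on O6.

**23 ⇒ 22 ⇒ 18 + 21.** The C7=C8 π bond is taken back to C7H2–C8H, and the ester C(=O)–O6 bond is cut. The enone can only be formed toward C8 because C10 is attached to the quaternary C1, and the ester bond is the convergent junction with the aromatic acid. This separates the arene from the terpenoid core. The forward acylation must find one free hydroxyl only (O6), and the dehydrogenation must give the endocyclic alkene.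

**18 ⇒ 16 ⇒ 14.** The C8–CH3 bond is cut, and a methoxycarbonyl group at C8 and a silyl group on O9 are put back. As a β-keto ester enolate, C8 is the only nucleophilic carbon, so the methyl group goes to C8 and never to C10; the ester is then excised. This leads back to exactly the substitution pattern that the key step delivers. The forward alkylation must be C-selective and must tolerate the free O6–H.

**14 ⇒ 12.** The C5–H and C6–O bonds are cut together. H5 and O6 are cis (both α), which is the retron of a hydroboration–oxidation of a C5=C6 double bond, the very alkene the Cope step leaves. Two stereocentres are cleared in one operation. The forward step needs boron at C6 (fixed by the substitution pattern), attack on the α face, and chemoselectivity over the push–pull C8=C9 bond.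

**12 ⇒ 11 ⇒ 7 + 10 (key disconnection).** The C1–C10 and C7–C8 bonds are cut. This opens ring B, removes the quaternary stereocentre C1 and leaves a monocyclic diene with a single stereocentre (C4) plus a three-carbon diazo reagent. In one sentence: ring B and C1 arise when the rhodium carbenoid from 10 cyclopropanates the vinyl group of 7 and the cis-divinylcyclopropane 11 undergoes Cope rearrangement. The forward step needs cyclopropanation at the vinyl group only, cis-divinyl geometry, a catalyst-set configuration at C6 and C8 of 11 that places C10 on the α face of C1, and a Cope rearrangement onto a fully substituted alkene terminus.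

**7 ⇒ 6 ⇒ 4 ⇒ 2 ⇒ 1.** The C6=C7 bond (olefination) and the C5=C1 bond (aldol condensation) are cut, and the two carbonyl carbons of 4 (C6 and C1) are rejoined as the C=C bond of a cyclohexene. 4 is the ozonolysis product of a p-menthene whose carbinol carbon is C4. The hard-to-make tertiary carbinol stereocentre therefore comes from 1, and the six-membered ring is recut to ring A. The forward aldol must close through the aldehyde α-carbon onto the ketone and lose water toward C1, not toward C4.

**10 ⇒ 9 ⇒ 8 and 21 ⇒ 19.** The O–Si bond and the C=N2 bond of 10 are cut back to the acetoacetate 8; the O–Si bond of 21 is cut back to 19. Both branches start from commercial compounds and need only standard chemoselective silylation and diazo transfer.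

## Other disconnections considered

**Alternative 1:** Cut C7=C8. The forward key step is ring-closing metathesis of the triol-diene A1 with the second-generation Grubbs catalyst RuCl2(=CHPh)(H2IMes)(PCy3) to the cycloheptene triol A2, followed by acylation at O6. This is the first disconnection that comes to mind. It is set aside for three reasons:
- A1 already contains all five stereocentres, so the quaternary C1 and the C4–C5–C6 triad would have to be built on a monocyclic ring with no help from ring B.
- The closure joins a 1,1-disubstituted alkene to a vinyl group, both flanked by allylic oxygens and one of them two bonds from a quaternary carbon, which is an unfavourable metathesis case.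
- The two secondary allylic hydroxyls of A2 would still have to be told apart.

The metathesis closes the ring but solves none of the stereochemical problem, and the step count to A1 is expected to exceed that of the whole chosen route.

**Alternative 2:** Make C1–C5 and C9–C10 and sacrifice C5–C9. The forward key step is an intramolecular de Mayo reaction: irradiation of the enol of the 2-substituted 4-methylcyclopentane-1,3-dione A3 gives a (2+2) adduct between the enol C5=C9 bond and the isopropenyl unit C1=C10, and retro-aldol opening of the cyclobutanol gives the ring-B 6,9-dione A4. The 1,4-dioxygen pattern of ring B fits this reaction well. It is set aside for four reasons: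
- A3 is a tertiary aldol of a 1,3-dione and is expected to fragment by retro-aldol before it can be irradiated.
- The two enol tautomers would place the methyl on C8 or on C7.
- C1 would be controlled only remotely by C4, and C5 only by equilibration next to a ketone that also activates loss of O4.
- A4 still needs two stereoselective carbonyl reductions, their differentiation, and the C7=C8 bond.

**Alternative 3:** Cut both C–O bonds at C6 and C9. The forward key step is a (4+2) cycloaddition of singlet oxygen to the α face of the 6,8-diene A5, giving endoperoxide A6, followed by O–O reduction to the cis-1,4-diol. This sets the cis relation of O6 and O9 by mechanism, which is its real attraction. It is set aside because: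
- It leaves the skeleton unsolved: A5 still needs the trans-fused ring B and the quaternary C1 from some other ring construction.
- It produces two secondary allylic alcohols that must be told apart before mono-acylation.
- The Schenck ene reaction at the C8 methyl and at C10 competes.

The chosen step builds ring B and C1 and brings in O9 at the same time, so it settles a larger share of the problem.

Key step: step 7

Assumptions:
- Commercial (S)-(+)-terpinen-4-ol is taken as enantiomerically pure; material of lower optical purity would be upgraded before use.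
- The (S) antipode of the dirhodium catalyst is written by analogy with the usual facial model for donor/acceptor carbenoids; should the sense of induction be opposite for this diene, the (R) antipode is used instead.

## Route

Step 1
Reactants: 1 (S)-(+)-terpinen-4-ol [(1S)-4-methyl-1-(propan-2-yl)cyclohex-3-en-1-ol]
Product: 2 (S)-triethyl{[4-methyl-1-(propan-2-yl)cyclohex-3-en-1-yl]oxy}silane
Conditions: TESOTf, 2,6-lutidine, CH2Cl2, 0 °C to rt
Reagents that add atoms: triethylsilyl trifluoromethanesulfonate, CC[Si](CC)(CC)OS(=O)(=O)C(F)(F)F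
Why: Silyl triflate silylation of a hindered tertiary alcohol; the stereocentre is not touched. The ether blocks O–H insertion of the carbenoid in step 7 and hydroxyl-directed delivery of borane to the β face in step 8.

Step 2
Reactants: 2 (S)-triethyl{[4-methyl-1-(propan-2-yl)cyclohex-3-en-1-yl]oxy}silane
Product: 4 (3S)-6-oxo-3-(propan-2-yl)-3-(triethylsilyloxy)heptanal, via ozonide 3 (not isolated)
Conditions: O3, CH2Cl2, −78 °C; then PPh3, −78 °C to rt
Reagents that add atoms: ozone, [O-][O+]=O
Why: Ozonolysis of the only C=C bond gives ozonide 3, and reductive cleavage by the phosphine gives the 1,6-keto aldehyde. The two former alkene carbons become the ketone carbon (later C1) and the aldehyde carbon (later C6); C4 is untouched.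

Step 3
Reactants: 4 (3S)-6-oxo-3-(propan-2-yl)-3-(triethylsilyloxy)heptanal
Product: 6 (5R)-2-methyl-5-(propan-2-yl)-5-(triethylsilyloxy)cyclopent-1-ene-1-carbaldehyde, via ketol 5 (not isolated)
Conditions: piperidine (0.2 equiv), AcOH (0.2 equiv), toluene, 60–80 °C, 4 Å molecular sieves
Reagents that add atoms: none
Why: Amine/acid-catalysed intramolecular aldol condensation of a 1,6-keto aldehyde: the aldehyde enamine closes (5-enolexo) onto the methyl ketone to ketol 5, and the free tertiary hydroxyl is lost into conjugation. The silylated O4 is a poorer, non-hydrogen-bonded leaving group than the aldol hydroxyl, and C4 is not enolisable.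

Step 4
Reactants: 6 (5R)-2-methyl-5-(propan-2-yl)-5-(triethylsilyloxy)cyclopent-1-ene-1-carbaldehyde
Product: 7 triethyl{[(1R)-2-ethenyl-3-methyl-1-(propan-2-yl)cyclopent-2-en-1-yl]oxy}silane
Conditions: Ph3PCH3Br, KOtBu, THF, 0 °C to rt
Reagents that add atoms: methyltriphenylphosphonium bromide, C[P+](c1ccccc1)(c1ccccc1)c1ccccc1.[Br-]
Why: Wittig methylenation; the non-stabilised ylide adds 1,2 to the enal and gives the 2-vinylcyclopentene C7=C6–C5=C1.

Step 5
Reactants: 8 methyl acetoacetate (methyl 3-oxobutanoate)
Product: 9 methyl 2-diazo-3-oxobutanoate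
Conditions: 4-acetamidobenzenesulfonyl azide, Et3N, MeCN, 0 °C to rt
Reagents that add atoms: 4-acetamidobenzenesulfonyl azide, CC(=O)Nc1ccc(cc1)S(=O)(=O)N=[N+]=[N-]
Why: Regitz diazo transfer to an active methylene compound.

Step 6
Reactants: 9 methyl 2-diazo-3-oxobutanoate
Product: 10 methyl 3-(tert-butyldimethylsilyloxy)-2-diazobut-3-enoate
Conditions: TBSOTf, Et3N, CH2Cl2, 0 °C
Reagents that add atoms: tert-butyldimethylsilyl trifluoromethanesulfonate, CC(C)(C)[Si](C)(C)OS(=O)(=O)C(F)(F)F
Why: Silyl triflate/amine O-silylation of the acetyl group of a 2-diazo-1,3-dicarbonyl compound. The product is a donor/acceptor vinylcarbenoid precursor that carries C8 (carbene carbon), C9 (oxygenated) and C10.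

Step 7
Reactants: 7 triethyl{[(1R)-2-ethenyl-3-methyl-1-(propan-2-yl)cyclopent-2-en-1-yl]oxy}silane; 10 methyl 3-(tert-butyldimethylsilyloxy)-2-diazobut-3-enoate
Product: 12 methyl 9-(tert-butyldimethylsilyloxy)-1β-methyl-4α-(propan-2-yl)-4β-(triethylsilyloxy)bicyclo[5.3.0]deca-5,8-diene-8-carboxylate, via divinylcyclopropane 11 (not isolated)
Conditions: Rh2(S-PTAD)4 [dirhodium tetrakis((S)-(1-adamantyl)(N-phthalimido)acetate)] (1 mol %), 10 (1.5 equiv, slow addition), hexanes, −26 °C to rt; then toluene, 90 °C
Reagents that add atoms: none
Why: Tandem cyclopropanation/Cope rearrangement, the formal (4+3) cycloaddition of a rhodium vinylcarbenoid with a diene, a known reaction type that also accepts 1-vinylcycloalkenes with a fully substituted distal carbon. The dirhodium tetracarboxylate (divalent rhodium) converts 10 into the electrophilic donor/acceptor carbenoid, which adds in an asynchronous concerted way to the monosubstituted vinyl group C6=C7 of 7 (the tetrasubstituted C5=C1 bond is too hindered), with the ester trans and the siloxyvinyl group cis to the cyclopentenyl group as is general for donor/acceptor carbenoids; this gives the cis-divinylcyclopropane 11 and forms C7–C8 (and transiently C6–C8). On warming, 11 undergoes the [3,3] shift through the boat transition state with both vinyl groups endo: C6–C8 breaks, C1–C10 forms, and the three-membered ring expands to ring B (3 to 7, a sigmatropic ring expansion), leaving the cis double bonds C5=C6 and C8=C9. C6 and C8 of 11 are set by the chiral catalyst; the only stereocentre that survives, C1, is set by the stereospecific boat geometry, because C10 can reach C1 only on the face of the cyclopentene over which the C6–C8 bond lies, and the 2S configuration of 11 fixes this as the α face (reagent control relayed through 11, not control by C4). The Z-methyl group on C1 and the neighbouring quaternary C4 slow the Cope step, hence the heating. Regiochemistry is fixed by connectivity: the carbene carbon becomes C8 and the unsubstituted vinyl terminus becomes C10. The selectivities needed are chemoselectivity for the vinyl group (sterics), cis-divinyl geometry (donor/acceptor carbenoid) and facial selectivity in the cyclopropanation (catalyst).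

Step 8
Reactants: 12 methyl 9-(tert-butyldimethylsilyloxy)-1β-methyl-4α-(propan-2-yl)-4β-(triethylsilyloxy)bicyclo[5.3.0]deca-5,8-diene-8-carboxylate
Product: 14 methyl 9-(tert-butyldimethylsilyloxy)-6α-hydroxy-1β-methyl-4α-(propan-2-yl)-4β-(triethylsilyloxy)-5α-bicyclo[5.3.0]dec-8-ene-8-carboxylate, via alkylborane 13 (not isolated)
Conditions: BH3·THF, THF, 0 °C to rt; then NaBO3·4H2O, THF/H2O, rt
Reagents that add atoms: sodium perborate, [Na+].[O-]OB=O
Why: Hydroboration–oxidation: syn addition of H–B across C5=C6 with boron on the less substituted C6, then oxidation with retention, sets H5 and O6 cis in one operation. Attack is expected on the α face, anti to the angular C1 methyl and to the bulky silyloxy group on C4, which gives the trans ring fusion (5α-H) and 6α-OH. The tetrasubstituted push–pull C8=C9 bond reacts much more slowly with borane.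

Step 9
Reactants: 14 methyl 9-(tert-butyldimethylsilyloxy)-6α-hydroxy-1β-methyl-4α-(propan-2-yl)-4β-(triethylsilyloxy)-5α-bicyclo[5.3.0]dec-8-ene-8-carboxylate
Product: 16 methyl 6α-hydroxy-1β,8-dimethyl-9-oxo-4α-(propan-2-yl)-4β-(triethylsilyloxy)-5α-bicyclo[5.3.0]decane-8-carboxylate (C8 epimers), via caesium enolate 15 (not isolated)
Conditions: CsF, MeI, DMF, 0 °C to rt
Reagents that add atoms: iodomethane, CI
Why: Fluoride cleaves the enol silyl ether to the β-keto ester enolate 15, which is C-methylated by iodomethane (fluoride-mediated regiospecific alkylation of a silyl enol ether). C8 is the only nucleophilic carbon, so C10 is never alkylated, and the alkyl triethylsilyl ether survives CsF. The configuration at C8 does not matter because C8 becomes sp2 in step 13.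

Step 10
Reactants: 16 methyl 6α-hydroxy-1β,8-dimethyl-9-oxo-4α-(propan-2-yl)-4β-(triethylsilyloxy)-5α-bicyclo[5.3.0]decane-8-carboxylate
Product: 18 6α-hydroxy-1β,8-dimethyl-4α-(propan-2-yl)-4β-(triethylsilyloxy)-5α-bicyclo[5.3.0]decan-9-one (C8 epimers), via lithium carboxylate 17 (not isolated)
Conditions: LiCl, H2O, DMSO, 150 °C
Reagents that add atoms: none
Why: Krapcho dealkoxycarbonylation: chloride demethylates the ester to carboxylate 17, which loses CO2 as a β-keto acid salt. The neutral conditions spare the silyl ether and the free hydroxyl.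

Step 11
Reactants: 19 vanillic acid (4-hydroxy-3-methoxybenzoic acid)
Product: 21 4-(tert-butyldimethylsilyloxy)-3-methoxybenzoic acid, via bis-silyl compound 20 (not isolated)
Conditions: TBSCl (2.5 equiv), imidazole, DMF, rt; then AcOH/THF/H2O, rt
Reagents that add atoms: tert-butyldimethylsilyl chloride, CC(C)(C)[Si](C)(C)Cl
Why: Both acidic hydroxyls are silylated, and the labile silyl ester of 20 is then hydrolysed selectively, leaving the aryl silyl ether.

Step 12
Reactants: 18 6α-hydroxy-1β,8-dimethyl-4α-(propan-2-yl)-4β-(triethylsilyloxy)-5α-bicyclo[5.3.0]decan-9-one; 21 4-(tert-butyldimethylsilyloxy)-3-methoxybenzoic acid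
Product: 22 6α-[4-(tert-butyldimethylsilyloxy)-3-methoxybenzoyloxy]-1β,8-dimethyl-4α-(propan-2-yl)-4β-(triethylsilyloxy)-5α-bicyclo[5.3.0]decan-9-one (C8 epimers)
Conditions: DCC, DMAP, CH2Cl2, 0 °C to rt
Reagents that add atoms: none
Why: Steglich esterification; the secondary C6–OH is the only free hydroxyl (O4 and the phenol are silylated), and acylation proceeds with retention at C6. Any transannular hemiketal between O6 and C9 is drained through the open hydroxy ketone.

Step 13
Reactants: 22 6α-[4-(tert-butyldimethylsilyloxy)-3-methoxybenzoyloxy]-1β,8-dimethyl-4α-(propan-2-yl)-4β-(triethylsilyloxy)-5α-bicyclo[5.3.0]decan-9-one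
Product: 23 6α-[4-(tert-butyldimethylsilyloxy)-3-methoxybenzoyloxy]-1β,8-dimethyl-4α-(propan-2-yl)-4β-(triethylsilyloxy)-5α-bicyclo[5.3.0]dec-7-en-9-one
Conditions: 2-iodoxybenzoic acid (IBX, 2 equiv), DMSO/toluene, 70 °C
Reagents that add atoms: none
Why: α,β-Dehydrogenation of a ketone with 2-iodoxybenzoic acid (enolisation toward C8, single-electron oxidation, loss of hydrogen from C7). The other α-carbon, C10, is attached to the quaternary C1, so only the C7=C8 enone can form, and the endocyclic 2-methyl enone is the more substituted conjugated product.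

Step 14
Reactants: 23 6α-[4-(tert-butyldimethylsilyloxy)-3-methoxybenzoyloxy]-1β,8-dimethyl-4α-(propan-2-yl)-4β-(triethylsilyloxy)-5α-bicyclo[5.3.0]dec-7-en-9-one
Product: 24 6α-[4-(tert-butyldimethylsilyloxy)-3-methoxybenzoyloxy]-9α-hydroxy-1β,8-dimethyl-4α-(propan-2-yl)-4β-(triethylsilyloxy)-5α-bicyclo[5.3.0]dec-7-ene
Conditions: (R)-2-methyl-CBS-oxazaborolidine (0.5 equiv), BH3·SMe2, THF, −30 °C
Reagents that add atoms: none
Why: Corey–Bakshi–Shibata reduction: the (R)-oxazaborolidine–borane complex binds the ketone with the α-methylvinyl flank (C8) as the large group and delivers hydride to the β face, giving the (9S)-alcohol (OH α, cis to O6) under reagent control, as established for 2-substituted cycloalkenones. Esters and silyl ethers are inert at this temperature.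

Step 15
Reactants: 24 6α-[4-(tert-butyldimethylsilyloxy)-3-methoxybenzoyloxy]-9α-hydroxy-1β,8-dimethyl-4α-(propan-2-yl)-4β-(triethylsilyloxy)-5α-bicyclo[5.3.0]dec-7-ene
Product: 25 CNP0189996.2, (3R,3aS,4S,7S,8aR)-3,7-dihydroxy-6,8a-dimethyl-3-(propan-2-yl)-1,2,3,3a,4,7,8,8a-octahydroazulen-4-yl 4-hydroxy-3-methoxybenzoate
Conditions: HF·pyridine, pyridine, THF, 0 °C to rt
Reagents that add atoms: none
Why: Fluoride cleavage of the aryl silyl ether and of the tertiary triethylsilyl ether under buffered, non-basic conditions, which avoids acyl migration from O6 and ionisation of the allylic positions. No stereocentre is touched.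

## Compound list

1 | (S)-(+)-terpinen-4-ol, (1S)-4-methyl-1-(propan-2-yl)cyclohex-3-en-1-ol | CC1=CC[C@](O)(C(C)C)CC1 | starting material
2 | (S)-triethyl{[4-methyl-1-(propan-2-yl)cyclohex-3-en-1-yl]oxy}silane | CC1=CC[C@](O[Si](CC)(CC)CC)(C(C)C)CC1 | intermediate
3 | secondary ozonide (1,2,4-trioxolane) of 2 | CC12CC[C@@](O[Si](CC)(CC)CC)(C(C)C)CC(OO1)O2 | intermediate (not isolated)
4 | (3S)-6-oxo-3-(propan-2-yl)-3-(triethylsilyloxy)heptanal | O=CC[C@](O[Si](CC)(CC)CC)(C(C)C)CCC(C)=O | intermediate
5 | (5R)-2-hydroxy-2-methyl-5-(propan-2-yl)-5-(triethylsilyloxy)cyclopentane-1-carbaldehyde (ketol, other centres mixed) | O=CC1C(C)(O)CC[C@@]1(O[Si](CC)(CC)CC)C(C)C | intermediate (not isolated)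
6 | (5R)-2-methyl-5-(propan-2-yl)-5-(triethylsilyloxy)cyclopent-1-ene-1-carbaldehyde | O=CC1=C(C)CC[C@@]1(O[Si](CC)(CC)CC)C(C)C | intermediate
7 | triethyl{[(1R)-2-ethenyl-3-methyl-1-(propan-2-yl)cyclopent-2-en-1-yl]oxy}silane | C=CC1=C(C)CC[C@@]1(O[Si](CC)(CC)CC)C(C)C | intermediate
8 | methyl acetoacetate | COC(=O)CC(C)=O | starting material
9 | methyl 2-diazo-3-oxobutanoate | COC(=O)C(=[N+]=[N-])C(C)=O | intermediate
10 | methyl 3-(tert-butyldimethylsilyloxy)-2-diazobut-3-enoate | COC(=O)C(=[N+]=[N-])C(=C)O[Si](C)(C)C(C)(C)C | intermediate
11 | methyl (1R,2S)-1-[1-(tert-butyldimethylsilyloxy)ethenyl]-2-[(5R)-2-methyl-5-(propan-2-yl)-5-(triethylsilyloxy)cyclopent-1-en-1-yl]cyclopropane-1-carboxylate | COC(=O)[C@]1(C(=C)O[Si](C)(C)C(C)(C)C)C[C@H]1C2=C(C)CC[C@@]2(O[Si](CC)(CC)CC)C(C)C | intermediate (not isolated)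
12 | methyl 9-(tert-butyldimethylsilyloxy)-1β-methyl-4α-(propan-2-yl)-4β-(triethylsilyloxy)bicyclo[5.3.0]deca-5,8-diene-8-carboxylate | COC(=O)C1=C(O[Si](C)(C)C(C)(C)C)C[C@@]2(C)CC[C@@](O[Si](CC)(CC)CC)(C(C)C)C2=CC1 | intermediate
13 | 6α-boryl adduct of 12 (5α-H, monoalkylborane) | COC(=O)C1=C(O[Si](C)(C)C(C)(C)C)C[C@@]2(C)CC[C@@](O[Si](CC)(CC)CC)(C(C)C)[C@@H]2[C@@H](B)C1 | intermediate (not isolated)
14 | methyl 9-(tert-butyldimethylsilyloxy)-6α-hydroxy-1β-methyl-4α-(propan-2-yl)-4β-(triethylsilyloxy)-5α-bicyclo[5.3.0]dec-8-ene-8-carboxylate | COC(=O)C1=C(O[Si](C)(C)C(C)(C)C)C[C@@]2(C)CC[C@@](O[Si](CC)(CC)CC)(C(C)C)[C@@H]2[C@@H](O)C1 | intermediate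
15 | caesium enolate of the desilylated β-keto ester from 14 | [Cs+].COC(=O)C1=C([O-])C[C@@]2(C)CC[C@@](O[Si](CC)(CC)CC)(C(C)C)[C@@H]2[C@@H](O)C1 | intermediate (not isolated)
16 | methyl 6α-hydroxy-1β,8-dimethyl-9-oxo-4α-(propan-2-yl)-4β-(triethylsilyloxy)-5α-bicyclo[5.3.0]decane-8-carboxylate (C8 epimers) | COC(=O)C1(C)C(=O)C[C@@]2(C)CC[C@@](O[Si](CC)(CC)CC)(C(C)C)[C@@H]2[C@@H](O)C1 | intermediate
17 | lithium carboxylate from 16 | [Li+].[O-]C(=O)C1(C)C(=O)C[C@@]2(C)CC[C@@](O[Si](CC)(CC)CC)(C(C)C)[C@@H]2[C@@H](O)C1 | intermediate (not isolated)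
18 | 6α-hydroxy-1β,8-dimethyl-4α-(propan-2-yl)-4β-(triethylsilyloxy)-5α-bicyclo[5.3.0]decan-9-one (C8 epimers) | CC1C(=O)C[C@@]2(C)CC[C@@](O[Si](CC)(CC)CC)(C(C)C)[C@@H]2[C@@H](O)C1 | intermediate
19 | vanillic acid | COc1cc(C(=O)O)ccc1O | starting material
20 | tert-butyldimethylsilyl 4-(tert-butyldimethylsilyloxy)-3-methoxybenzoate | COc1cc(C(=O)O[Si](C)(C)C(C)(C)C)ccc1O[Si](C)(C)C(C)(C)C | intermediate (not isolated)
21 | 4-(tert-butyldimethylsilyloxy)-3-methoxybenzoic acid | COc1cc(C(=O)O)ccc1O[Si](C)(C)C(C)(C)C | intermediate
22 | 6α-[4-(tert-butyldimethylsilyloxy)-3-methoxybenzoyloxy]-1β,8-dimethyl-4α-(propan-2-yl)-4β-(triethylsilyloxy)-5α-bicyclo[5.3.0]decan-9-one (C8 epimers) | CC1C(=O)C[C@@]2(C)CC[C@@](O[Si](CC)(CC)CC)(C(C)C)[C@@H]2[C@@H](OC(=O)c3ccc(O[Si](C)(C)C(C)(C)C)c(OC)c3)C1 | intermediate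
23 | 6α-[4-(tert-butyldimethylsilyloxy)-3-methoxybenzoyloxy]-1β,8-dimethyl-4α-(propan-2-yl)-4β-(triethylsilyloxy)-5α-bicyclo[5.3.0]dec-7-en-9-one | O=C1C[C@@]2(C)CC[C@@](O[Si](CC)(CC)CC)(C(C)C)[C@@H]2[C@@H](OC(=O)c3ccc(O[Si](C)(C)C(C)(C)C)c(OC)c3)C=C1C | intermediate
24 | 6α-[4-(tert-butyldimethylsilyloxy)-3-methoxybenzoyloxy]-9α-hydroxy-1β,8-dimethyl-4α-(propan-2-yl)-4β-(triethylsilyloxy)-5α-bicyclo[5.3.0]dec-7-ene | O[C@H]1C[C@@]2(C)CC[C@@](O[Si](CC)(CC)CC)(C(C)C)[C@@H]2[C@@H](OC(=O)c3ccc(O[Si](C)(C)C(C)(C)C)c(OC)c3)C=C1C | intermediate
25 | CNP0189996.2, (3R,3aS,4S,7S,8aR)-3,7-dihydroxy-6,8a-dimethyl-3-(propan-2-yl)-1,2,3,3a,4,7,8,8a-octahydroazulen-4-yl 4-hydroxy-3-methoxybenzoate | COc1cc(C(=O)O[C@H]2C=C(C)[C@@H](O)C[C@@]3(C)CC[C@@](O)(C(C)C)[C@H]23)ccc1O | target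

## Step count and least certain steps

Total step count: 15. Longest linear sequence: 12 steps (1, 2, 3, 4, 7, 8, 9, 10, 12, 13, 14, 15); steps 5–6 and step 11 are side branches.

**Step 7 (key step).** The most likely failure is slow Cope rearrangement on the α face. In the boat transition state the C9 silyloxy group lies over C4 on the side of the isopropyl group, and C1 carries a Z-methyl group. If the donor/acceptor cyclopropane undergoes stereomutation at the temperature then needed, the configuration at C1 is eroded, or the rearrangement is diverted to the β face. Sluggish cyclopropanation of the vinyl group next to the quaternary C4 is the second risk.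

The fallback takes the C4 stereocentre out of the cycloaddition; it sets out from 10 and returns at 12:
- Commercial 3-methylcyclopent-2-en-1-one F1 is iodinated (I2, pyridine, CH2Cl2) to 2-iodo-3-methylcyclopent-2-en-1-one F2.
- Stille coupling with tributyl(vinyl)stannane (Pd(PPh3)4, toluene, 90 °C) gives the achiral dienone 2-ethenyl-3-methylcyclopent-2-en-1-one F3.
- F3 and 10 under the conditions of step 7 give methyl (1R,2S)-1-[1-(tert-butyldimethylsilyloxy)ethenyl]-2-(2-methyl-5-oxocyclopent-1-en-1-yl)cyclopropane-1-carboxylate F4 and, after Cope rearrangement, methyl 9-(tert-butyldimethylsilyloxy)-1β-methyl-4-oxobicyclo[5.3.0]deca-5,8-diene-8-carboxylate F5. C1 is the only stereocentre of F5 and is set by the catalyst alone.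
- iPrMgCl/CeCl3 (THF, −78 °C) is expected to add to the C4 carbonyl anti to the angular methyl, giving methyl 9-(tert-butyldimethylsilyloxy)-4β-hydroxy-1β-methyl-4α-(propan-2-yl)bicyclo[5.3.0]deca-5,8-diene-8-carboxylate F6.
- TESOTf/2,6-lutidine then gives 12.

**Step 8.** The most likely failure is poor facial selectivity of the hydroboration. The cyclohepta-1,4-diene can fold so that C8–C10 lie under the α face of C5=C6, while the β face carries the C1 methyl and the C4 silyloxy group; attack on the β face gives the cis ring fusion.

**Step 3.** The most likely failure is loss of the silyloxy group by β-elimination from the aldehyde enamine, or dehydration of the ketol toward C4 instead of C1, since both oxygens are β to the aldehyde. The fallback separates ring closure from water loss; it sets out from 4 and returns at 6. The aldol addition alone is run at 0 °C (pyrrolidine/AcOH, catalytic), ketol 5 is isolated, and only its free tertiary hydroxyl is activated and eliminated with the Burgess reagent (methyl N-(triethylammoniosulfonyl)carbamate, benzene, 50 °C). No new compound is needed (F0).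

**Step 14.** The most likely failure is poor facial selectivity because the substrate bias opposes the catalyst: the pseudoaxial C1 methyl shields the β face of the C9 carbonyl.

The fallback accepts the substrate-preferred alcohol and inverts it; it sets out from 23 and returns at 24:
- Luche reduction (NaBH4, CeCl3·7H2O, MeOH, −78 °C) on the α face gives the 9β-alcohol F7.
- Mitsunobu inversion with chloroacetic acid (PPh3, DIAD, toluene, 0 °C) gives the 9α-chloroacetate F8.
- Thiourea/NaHCO3 (EtOH, 50 °C) removes the chloroacetyl group selectively and gives 24.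

## Further compounds

F0 | step 3 | none | none
F1 | step 7 | 3-methylcyclopent-2-en-1-one | CC1=CC(=O)CC1
F2 | step 7 | 2-iodo-3-methylcyclopent-2-en-1-one | CC1=C(I)C(=O)CC1
F3 | step 7 | 2-ethenyl-3-methylcyclopent-2-en-1-one | C=CC1=C(C)CCC1=O
F4 | step 7 | methyl (1R,2S)-1-[1-(tert-butyldimethylsilyloxy)ethenyl]-2-(2-methyl-5-oxocyclopent-1-en-1-yl)cyclopropane-1-carboxylate | COC(=O)[C@]1(C(=C)O[Si](C)(C)C(C)(C)C)C[C@H]1C2=C(C)CCC2=O
F5 | step 7 | methyl 9-(tert-butyldimethylsilyloxy)-1β-methyl-4-oxobicyclo[5.3.0]deca-5,8-diene-8-carboxylate | COC(=O)C1=C(O[Si](C)(C)C(C)(C)C)C[C@@]2(C)CCC(=O)C2=CC1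
F6 | step 7 | methyl 9-(tert-butyldimethylsilyloxy)-4β-hydroxy-1β-methyl-4α-(propan-2-yl)bicyclo[5.3.0]deca-5,8-diene-8-carboxylate | COC(=O)C1=C(O[Si](C)(C)C(C)(C)C)C[C@@]2(C)CC[C@@](O)(C(C)C)C2=CC1
F7 | step 14 | 9β-hydroxy epimer of 24 | O[C@@H]1C[C@@]2(C)CC[C@@](O[Si](CC)(CC)CC)(C(C)C)[C@@H]2[C@@H](OC(=O)c3ccc(O[Si](C)(C)C(C)(C)C)c(OC)c3)C=C1C
F8 | step 14 | 9α-chloroacetate of 24 | ClCC(=O)O[C@H]1C[C@@]2(C)CC[C@@](O[Si](CC)(CC)CC)(C(C)C)[C@@H]2[C@@H](OC(=O)c3ccc(O[Si](C)(C)C(C)(C)C)c(OC)c3)C=C1C
A1 | alternative 1 | (triol-diene) 1β-methyl-4α-(propan-2-yl)cyclopentane bearing 4β-OH, a C5 (1-hydroxyprop-2-enyl) arm and a C1 (2-hydroxy-3-methylbut-3-enyl) arm | C=C(C)[C@@H](O)C[C@@]1(C)CC[C@@](O)(C(C)C)[C@@H]1[C@@H](O)C=C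
A2 | alternative 1 | 4β,6α,9α-trihydroxy-1β,8-dimethyl-4α-(propan-2-yl)-5α-bicyclo[5.3.0]dec-7-ene | O[C@H]1C[C@@]2(C)CC[C@@](O)(C(C)C)[C@@H]2[C@@H](O)C=C1C
A3 | alternative 2 | 2-[(3R)-3-hydroxy-2,6-dimethylhept-6-en-3-yl]-4-methylcyclopentane-1,3-dione | CC1CC(=O)C(C1=O)[C@](O)(C(C)C)CCC(C)=C
A4 | alternative 2 | 4β-hydroxy-1β,8-dimethyl-4α-(propan-2-yl)-5α-bicyclo[5.3.0]decane-6,9-dione | O=C1C[C@@]2(C)CC[C@@](O)(C(C)C)[C@@H]2C(=O)CC1C
A5 | alternative 3 | 1β,8-dimethyl-4α-(propan-2-yl)-5α-bicyclo[5.3.0]deca-6,8-dien-4β-ol | CC1=CC[C@@]2(C)CC[C@@](O)(C(C)C)[C@@H]2C=C1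
A6 | alternative 3 | 6α,9α-epidioxy-1β,8-dimethyl-4α-(propan-2-yl)-5α-bicyclo[5.3.0]dec-7-en-4β-ol | O1[C@H]2C[C@@]3(C)CC[C@@](O)(C(C)C)[C@@H]3[C@@H](O1)C=C2C
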